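**Retrosynthetic overview**
1. Target 6 ⇒ open-chain 1-(2,6-dihydroxyphenyl)octadecane-1,3-dione 5 by opening the O1–C2 bond of the pyran-4-one ring (forward: acid cyclodehydration).
2. 5 ⇒ key C–C disconnection between the CH2 on the future C2 and the next CH2 of the chain: terminal carbanion of the polyanion of 1-(2,6-dihydroxyphenyl)butane-1,3-dione 4 plus 1-bromotetradecane 3.
3. 4 ⇒ C2–C3 disconnection (chromone numbering): enolate of 2',6'-dihydroxyacetophenone 1 plus ethyl acetate 2 (crossed Claisen). The three components 1, 2 and 3 are joined in one flask.
4. Enabling feature: the ring O1–C2–C3–C4(=O)–C4a–C8a is a dehydrated aryl 1,3-diketone (C4 and C2 are its carbonyl carbons), so the exocyclic CH2 on C2 is the terminal, most nucleophilic carbon of the diketone polyanion. The 2,6-dihydroxyphenyl ring is symmetric, so closure through either OH gives the same ring and the other OH becomes the 5-OH.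
5. Ring order: the benzene ring is bought with 1; the pyran-4-one ring is closed last.

Key step: step 1

Assumption: the target has no stereocentre and no stereogenic double bond, so it is achiral and no stereocontrol is needed.
Remark: 4 and 5 are present in the flask as lithium salts; the compound list gives their neutral forms.

Step 1
Reactants: 1 2',6'-dihydroxyacetophenone; 2 ethyl acetate; 3 1-bromotetradecane
Product: 6 5-hydroxy-2-pentadecyl-4H-chromen-4-one, via butane-1,3-dione 4 (not isolated), via octadecane-1,3-dione 5 (not isolated)
Conditions: LDA (3.1 equiv), THF, −78 → −10 °C; 2 (1.1 equiv), −78 °C → rt; LDA (2.3 equiv), −78 → 0 °C; 3 (0.95 equiv), DMPU, 0 °C → rt; then conc. HCl, MeOH, 60 °C (one pot)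
Reagents that add atoms: none
Why: Three equivalents of LDA convert 1 into its dilithium phenoxide lithium enolate, which undergoes a crossed Claisen condensation with 2 to the lithium diketonate of 4 (the expelled ethoxide makes this stage irreversible); two further equivalents of LDA (one is consumed by the ethanol set free) remove a proton from the terminal CH3, and the tetralithio species attacks 3 in an SN2 reaction through this last-formed, least stabilised carbanion, which forms the CH2–CH2 bond and gives the salt of 5. Acidification releases 5, one phenol OH adds to the C3 ketone (6-exo-trig hemiketalisation), and loss of water gives the pyran-4-one ring of 6. The closest known reaction types are the acylation of lithium polyanions of o-hydroxyacetophenones, the terminal (gamma) alkylation of beta-diketone dianions (Hauser–Harris polyanion chemistry) and the acid cyclodehydration that ends a Baker–Venkataraman chromone synthesis. No stereocentre is formed. The step needs alkylation at the terminal carbon instead of the central carbon or oxygen, and mono- instead of dialkylation: the first is secured by the charge ordering of the polyanion (the lithium-chelated phenoxide and diketonate oxygens are far less nucleophilic than the terminal carbanion), the second by using 3 as the limiting component. The direction of ring closure needs no control, because the two phenol groups of the 2,6-dihydroxyphenyl ring are equivalent and the one not used becomes the 5-OH.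

**Compound list**
1 | 2',6'-dihydroxyacetophenone, 1-(2,6-dihydroxyphenyl)ethan-1-one | CC(=O)c1c(O)cccc1O | starting material
2 | ethyl acetate | CCOC(C)=O | starting material
3 | 1-bromotetradecane | CCCCCCCCCCCCCCBr | starting material
4 | 1-(2,6-dihydroxyphenyl)butane-1,3-dione (as its lithium salt in the flask) | CC(=O)CC(=O)c1c(O)cccc1O | intermediate
5 | 1-(2,6-dihydroxyphenyl)octadecane-1,3-dione (as its lithium salt in the flask, neutral after acidification) | CCCCCCCCCCCCCCCC(=O)CC(=O)c1c(O)cccc1O | intermediate
6 | 5-hydroxy-2-pentadecyl-4H-chromen-4-one | CCCCCCCCCCCCCCCc1cc(=O)c2c(O)cccc2o1 | target

Total step count: 1
Longest linear sequence: 1 step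

**Steps most likely to fail**
The route has one step, so the ranking has one entry.

1. Step 1. What may go wrong:
- The crossed Claisen stage may stop short of full conversion, so that ketone enolate is still present when the bromide is added and is alkylated at its own alpha-carbon.
- The tetralithio species may aggregate or precipitate, so that the SN2 reaction becomes slow and elimination of the bromide competes.
- Proton transfer from the product salt to unreacted polyanion may lead to a second alkylation at the same carbon.

Fallback (sets out from 1, comes back to the route at 5): the chain is brought in as a C16 acyl group instead of a C14 alkyl halide, so that no polyanion alkylation is needed. 1 is mono-O-acylated with commercial hexadecanoyl chloride (pyridine, CH2Cl2, 0 °C; the second OH should stay chelated to the ketone) to give 2-acetyl-3-hydroxyphenyl hexadecanoate F1. A Baker–Venkataraman rearrangement (KOt-Bu, THF, 0 °C → rt) moves the acyl group from oxygen to the acetyl carbon and gives 5. Compound 5 is then isolated and cyclodehydrated with HCl in MeOH at 60 °C, as in the last stage of step 1, to give 6.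

**Further compounds**
F1 | step 1 | 2-acetyl-3-hydroxyphenyl hexadecanoate | CCCCCCCCCCCCCCCC(=O)Oc1cccc(O)c1C(C)=O
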